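Add target and isomer of the product in the last reading of each earlier run, then divide by the equivalents of coupling partner. I did this first, because the catalyst's steps suggest why it should work.

all flasks: starting material 0.050 M (fed, over 10 min); free catalyst 1 mol%

| charge | coupling partner | second substrate | remark | time |
|---|---|---|---|---|
| theta | 1.2 equiv | 0.20 equiv | run made earlier |  |
| delta | 2.7 equiv | 0.20 equiv | run made earlier |  |
| flask | 1.80 equiv | 0.200 equiv |  | 3.0 h |

- theta (time / h: target / %, uncatalysed product / %, isomer of the product / %): 0.200: 7, 9, 1; 0.667: 6, 34, 4; 1.00: 9, 41, 5; 1.50: 6, 53, 2; 2.50: 8, 59, 8
- delta (time / h: target / %, uncatalysed product / %, isomer of the product / %): 0.200: 11, 19, 2; 0.333: 15, 38, 6; 0.667: 14, 56, 12; 1.33: 14, 65, 13; 2.50: 17, 69, 16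

(readings scatter by 2 percentage points)

1. why nothing more happens at 3.0 h, or that something still does (the coupling partner has run out first / no working catalyst is left / all of the starting material has reacted / it is still moving / forward and back rates have come level)
2. target at 3.0 h, in percent of the starting material charged
3. uncatalysed product at 3.0 h, in percent of the starting material charged
4. isomer of the product at 3.0 h, in percent of the starting material charged
5. amount of target if the flask were left three thousand times as long, in percent of the starting material charged

- candidate steps: starting material + coupling partner + free catalyst -> free catalyst + target; target + free catalyst <-> isomer of the product + free catalyst; second substrate + coupling partner + free catalyst -> free catalyst + second product; starting material + free catalyst -> spent catalyst; starting material + coupling partner -> uncatalysed product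
- the reaction counts as stopped when no species that holds the starting material changes by six tenths of a point or more over the second half of the time

On the candidate steps, free catalyst meeting starting material either turns over, which needs coupling partner, or is spent, which does not. So the turnovers before it dies should grow with the partner charge. I named the result g, the catalysed yield per equivalent, which is the usual turnover number taken per equivalent of partner.

| run | partner | target + isomer | per equivalent |
|---|---|---|---|
| theta | 1.2 equiv | 16.0% | 13.3% |
| delta | 2.7 equiv | 33.0% | 12.2% |

These are two separate flasks at the two ends of the partner range, and they give two separate readings of one number. They differ by 1.1 percentage points, less than the scatter of a single reading, so I trusted the number. Pooling both runs gave 12.6% of the charge per equivalent, and for the flask, between those ends, 22.6% of catalysed product.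

The forecast came lower than my figure, with target 12% and isomer 9%, which sum to 21.0%. It also gave uncatalysed product 73%, 12% of target after the long wait, and the verdict it is still moving. Its picture was “a catalyst killed by starting material after a limited number of turnovers”.

The flask gave the verdict it is still moving, with target 10.9%, isomer 9.97%, uncatalysed product 73.6% and 9.97% of target after the long wait, so the forecast stands on every count.

    starting material + coupling partner + free catalyst → free catalyst + target (k = 11.0 M⁻² s⁻¹)
    target + free catalyst ⇌ isomer of the product + free catalyst, rate k2*[free catalyst]*[target] forward; the back reaction follows from the equilibrium constant (K = 1.10, k = 3.70 M⁻¹ s⁻¹)
    second substrate + coupling partner + free catalyst → free catalyst + second product (k = 120 M⁻² s⁻¹)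
    starting material + free catalyst → spent catalyst (k = 0.0330 M⁻¹ s⁻¹)
    starting material + coupling partner → uncatalysed product (k = 0.00620 M⁻¹ s⁻¹)

Catalysed product came to 20.9%, or 11.6% per equivalent against my 12.6%. At 3.00 h spent catalyst stood at 97.9% of the catalyst charged, and the 4.53% of starting material left was going to uncatalysed product 53 times as fast as to target. The passing of starting material and free catalyst into spent catalyst is the largest single effect I can show, though not the main reason: with that step taken away, this flask holds 24.4% isomer, not 9.97%.

For a neighbour flask charged like this one but with 0.720 equiv of coupling partner, g gives 9.07% of catalysed product. That neighbour computes to 7.73%, with free catalyst at 0%.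

(The data were generated by integration with constants of no real substance, and the scatter is random.)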